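**Strategy.** Everything rests on opening the dihydrobenzofuran ring at its O1–C2 bond. The key step exploits that C2 is benzylic to the pendant guaiacyl ring and para to that ring's oxygen, while O1 is a phenol oxygen held ortho to C3 on the benzo ring. In one operation acid unmasks the phenol, ionises C2 to a quinone-methide-type cation and closes the furan ring trans to the C3 hydroxymethyl group, whichever carbinol epimer enters. The precursor is an open-chain, aldol-derived 1,2-diarylpropane-1,3-diol with a MOM-masked phenol. A diol of the antipodal aldol series, oxidised instead of cyclised, becomes the keto arm. Negishi coupling and trans-selective lactone alkylation assemble the butyrolactone core.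

Key step: step 6

Remark: the aldol carbinol centre is sacrificial in both arms (ionised in step 6, oxidised in step 21), so each aldol only has to fix the aryl-bearing carbon; (R)-paraconic acid is taken as a purchasable single enantiomer.

Step 1
Reactants: 1 5-bromo-2-hydroxy-3-methoxybenzaldehyde
Product: 2 5-bromo-3-methoxy-2-(methoxymethoxy)benzaldehyde
Conditions: MOMCl, i-Pr2NEt, CH2Cl2, 0 °C to rt
Reagents that add atoms: chloromethyl methyl ether (COCCl)
Why: Williamson-type O-alkylation of the phenol with the α-chloro ether gives a methoxymethyl acetal that should survive base, hydride and boron enolate chemistry and fall off in the acid of step 6.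

Step 2
Reactants: 2 5-bromo-3-methoxy-2-(methoxymethoxy)benzaldehyde
Product: 4 2-[5-bromo-3-methoxy-2-(methoxymethoxy)phenyl]acetic acid, via trichloromethyl carbinol 3 (not isolated)
Conditions: CHCl3, DBU, 0 °C to rt; then NaBH4, NaOH, t-BuOH, 55 °C; citric acid work-up
Reagents that add atoms: chloroform (ClC(Cl)Cl); sodium hydroxide ([Na+].[OH-])
Why: Base-mediated trichloromethide addition to the aldehyde followed by a reductive Jocic reaction (the alkoxide closes to a gem-dichloroepoxide, hydride opens it at the benzylic carbon and the acyl chloride is hydrolysed) should give the one-carbon-homologated arylacetic acid in one flask without touching the acetal or the aryl bromide.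

Step 3
Reactants: 4 2-[5-bromo-3-methoxy-2-(methoxymethoxy)phenyl]acetic acid; 5 (S)-4-benzyloxazolidin-2-one
Product: 7 (S)-4-benzyl-3-{2-[5-bromo-3-methoxy-2-(methoxymethoxy)phenyl]acetyl}oxazolidin-2-one, via mixed pivalic anhydride 6 (not isolated)
Conditions: t-BuCOCl, Et3N, THF, −20 °C; then LiCl, 5, −20 °C to rt
Reagents that add atoms: none
Why: N-Acylation of the oxazolidinone by the mixed pivalic anhydride, assisted by LiCl, installs the chiral auxiliary.

Step 4
Reactants: 7 (S)-4-benzyl-3-{2-[5-bromo-3-methoxy-2-(methoxymethoxy)phenyl]acetyl}oxazolidin-2-one; 8 4-(benzyloxy)-3-methoxybenzaldehyde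
Product: 10 (S)-4-benzyl-3-{(2S,3S)-3-[4-(benzyloxy)-3-methoxyphenyl]-2-[5-bromo-3-methoxy-2-(methoxymethoxy)phenyl]-3-hydroxypropanoyl}oxazolidin-2-one, via Z boron enolate 9 (not isolated)
Conditions: n-Bu2BOTf, i-Pr2NEt, CH2Cl2, −78 to 0 °C; 8, −78 to 0 °C; then pH 7 buffer, MeOH, 30% H2O2, 0 °C
Reagents that add atoms: none
Why: Evans syn aldol reaction, in which the Z boron enolate reacts through a closed chair transition state on the face remote from the benzyl group of the auxiliary, should set the aryl-bearing carbon as S (the future C3 of the dihydrobenzofuran, R once the substituent priorities change) together with a syn carbinol whose configuration is not needed later.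

Step 5
Reactants: 10 (S)-4-benzyl-3-{(2S,3S)-3-[4-(benzyloxy)-3-methoxyphenyl]-2-[5-bromo-3-methoxy-2-(methoxymethoxy)phenyl]-3-hydroxypropanoyl}oxazolidin-2-one
Product: 11 (1S,2R)-1-[4-(benzyloxy)-3-methoxyphenyl]-2-[5-bromo-3-methoxy-2-(methoxymethoxy)phenyl]propane-1,3-diol
Conditions: LiBH4, MeOH (1 equiv), THF, 0 °C
Reagents that add atoms: none
Why: Reductive cleavage of the N-acyl oxazolidinone by LiBH4 gives the primary alcohol without epimerising the aryl-bearing centre and returns the auxiliary.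

Step 6
Reactants: 11 (1S,2R)-1-[4-(benzyloxy)-3-methoxyphenyl]-2-[5-bromo-3-methoxy-2-(methoxymethoxy)phenyl]propane-1,3-diol
Product: 13 [(2S,3R)-2-[4-(benzyloxy)-3-methoxyphenyl]-5-bromo-7-methoxy-2,3-dihydro-1-benzofuran-3-yl]methanol, via free phenol 12 (not isolated)
Conditions: HCl (3 M in MeOH), THF, 0 °C to rt
Reagents that add atoms: none
Why: Acid first cleaves the methoxymethyl acetal to the phenol and then ionises the secondary carbinol (C2 of the future ring), which is benzylic and para to the benzyloxy oxygen, to a para-quinone-methide-type oxocarbenium ion that the ortho phenol oxygen captures. The closest known reaction type is the acid-mediated, biomimetic closure of phenylcoumarans from 1,2-diarylpropane-1,3-diols and of pterocarpans from MOM-protected isoflavanols. The five-membered ring closes in a 5-exo-trig mode on the exocyclic cationic carbon. The new C2 centre is controlled by the existing C3 centre: the aryl group should settle trans to the hydroxymethyl group, and because the cation is planar and closure is reversible under acid, both carbinol epimers should converge on the trans (2S,3R) isomer. The step needs O-cyclisation to beat loss of formaldehyde from the cation (stilbene formation), elimination, methyl ether formation and attack by the primary alcohol; the phenol capture is intramolecular and five-membered, the methyl ether re-ionises, an oxetane would be strained, and the aryl benzyl ether and aryl bromide are inert to dilute HCl.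

Step 7
Reactants: 13 [(2S,3R)-2-[4-(benzyloxy)-3-methoxyphenyl]-5-bromo-7-methoxy-2,3-dihydro-1-benzofuran-3-yl]methanol
Product: 14 tert-butyl{[(2S,3R)-2-[4-(benzyloxy)-3-methoxyphenyl]-5-bromo-7-methoxy-2,3-dihydro-1-benzofuran-3-yl]methoxy}dimethylsilane
Conditions: TBSCl, imidazole, DMF, rt
Reagents that add atoms: tert-butyldimethylsilyl chloride (CC(C)(C)[Si](C)(C)Cl)
Why: Imidazole-mediated silylation of the primary alcohol protects it for the organolithium, bromination and enolate steps.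

Step 8
Reactants: 14 tert-butyl{[(2S,3R)-2-[4-(benzyloxy)-3-methoxyphenyl]-5-bromo-7-methoxy-2,3-dihydro-1-benzofuran-3-yl]methoxy}dimethylsilane
Product: 17 [(2S,3R)-2-[4-(benzyloxy)-3-methoxyphenyl]-3-{[(tert-butyldimethylsilyl)oxy]methyl}-7-methoxy-2,3-dihydro-1-benzofuran-5-yl]methanol, via aryllithium 15 (not isolated), via aldehyde 16 (not isolated)
Conditions: n-BuLi, THF, −78 °C; DMF, −78 to 0 °C; then MeOH, NaBH4, 0 °C
Reagents that add atoms: N,N-dimethylformamide (CN(C)C=O)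
Why: Bromine–lithium exchange at −78 °C should outrun deprotonation, the aryllithium is formylated by DMF (Bouveault aldehyde synthesis) and the aldehyde released on adding methanol is reduced in the same flask by NaBH4.

Step 9
Reactants: 17 [(2S,3R)-2-[4-(benzyloxy)-3-methoxyphenyl]-3-{[(tert-butyldimethylsilyl)oxy]methyl}-7-methoxy-2,3-dihydro-1-benzofuran-5-yl]methanol
Product: 18 {[(2S,3R)-2-[4-(benzyloxy)-3-methoxyphenyl]-5-(bromomethyl)-7-methoxy-2,3-dihydro-1-benzofuran-3-yl]methoxy}(tert-butyl)dimethylsilane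
Conditions: CBr4, PPh3, CH2Cl2, 0 °C
Reagents that add atoms: carbon tetrabromide (BrC(Br)(Br)Br)
Why: The Appel reaction converts the electron-rich benzylic alcohol into the bromide under neutral conditions that should not disturb the silyl ether or the dihydrobenzofuran.

Step 10
Reactants: 1 5-bromo-2-hydroxy-3-methoxybenzaldehyde
Product: 19 2-(benzyloxy)-5-bromo-3-methoxybenzaldehyde
Conditions: BnBr, K2CO3, DMF, 60 °C
Reagents that add atoms: benzyl bromide (BrCc1ccccc1)
Why: Williamson etherification gives a benzyl ether that should last until the final hydrogenolysis.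

Step 11
Reactants: 19 2-(benzyloxy)-5-bromo-3-methoxybenzaldehyde
Product: 21 2-[2-(benzyloxy)-5-bromo-3-methoxyphenyl]acetic acid, via trichloromethyl carbinol 20 (not isolated)
Conditions: CHCl3, DBU, 0 °C to rt; then NaBH4, NaOH, t-BuOH, 55 °C; acidic work-up
Reagents that add atoms: chloroform (ClC(Cl)Cl); sodium hydroxide ([Na+].[OH-])
Why: As in step 2, trichloromethide addition and reductive Jocic reaction should deliver the one-carbon-homologated arylacetic acid.

Step 12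
Reactants: 21 2-[2-(benzyloxy)-5-bromo-3-methoxyphenyl]acetic acid; 22 (R)-4-benzyloxazolidin-2-one
Product: 24 (R)-4-benzyl-3-{2-[2-(benzyloxy)-5-bromo-3-methoxyphenyl]acetyl}oxazolidin-2-one, via mixed pivalic anhydride 23 (not isolated)
Conditions: t-BuCOCl, Et3N, THF, −20 °C; then LiCl, 22, −20 °C to rt
Reagents that add atoms: none
Why: Mixed-anhydride N-acylation as in step 3, now with the R auxiliary that will induce the opposite configuration.

Step 13
Reactants: 24 (R)-4-benzyl-3-{2-[2-(benzyloxy)-5-bromo-3-methoxyphenyl]acetyl}oxazolidin-2-one; 8 4-(benzyloxy)-3-methoxybenzaldehyde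
Product: 26 (R)-4-benzyl-3-{(2R,3R)-3-[4-(benzyloxy)-3-methoxyphenyl]-2-[2-(benzyloxy)-5-bromo-3-methoxyphenyl]-3-hydroxypropanoyl}oxazolidin-2-one, via Z boron enolate 25 (not isolated)
Conditions: n-Bu2BOTf, i-Pr2NEt, CH2Cl2, −78 to 0 °C; 8, −78 to 0 °C; then pH 7 buffer, MeOH, 30% H2O2, 0 °C
Reagents that add atoms: none
Why: Evans syn aldol reaction with the enantiomeric auxiliary, whose benzyl group shields the other enolate face in the chair transition state, should set the aryl-bearing carbon as R (S in the diol and in the final ketone) while the syn carbinol centre will later be oxidised away.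

Step 14
Reactants: 26 (R)-4-benzyl-3-{(2R,3R)-3-[4-(benzyloxy)-3-methoxyphenyl]-2-[2-(benzyloxy)-5-bromo-3-methoxyphenyl]-3-hydroxypropanoyl}oxazolidin-2-one
Product: 27 (1R,2S)-1-[4-(benzyloxy)-3-methoxyphenyl]-2-[2-(benzyloxy)-5-bromo-3-methoxyphenyl]propane-1,3-diol
Conditions: LiBH4, MeOH (1 equiv), THF, 0 °C
Reagents that add atoms: none
Why: LiBH4 reductive removal of the auxiliary as in step 5 leaves the aryl-bearing centre untouched.

Step 15
Reactants: 27 (1R,2S)-1-[4-(benzyloxy)-3-methoxyphenyl]-2-[2-(benzyloxy)-5-bromo-3-methoxyphenyl]propane-1,3-diol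
Product: 28 (1R,2S)-1-[4-(benzyloxy)-3-methoxyphenyl]-2-[2-(benzyloxy)-5-bromo-3-methoxyphenyl]-1,3-bis[(tert-butyldimethylsilyl)oxy]propane
Conditions: TBSOTf, 2,6-lutidine, CH2Cl2, −78 to 0 °C
Reagents that add atoms: tert-butyldimethylsilyl trifluoromethanesulfonate (CC(C)(C)[Si](C)(C)OS(=O)(=O)C(F)(F)F)
Why: Silylation of both hydroxyl groups with the silyl triflate and a hindered base gives ethers that tolerate the organozinc and lithium amide reagents ahead.

Step 16
Reactants: 29 (R)-paraconic acid [(3R)-5-oxooxolane-3-carboxylic acid]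
Product: 30 (S)-4-(hydroxymethyl)oxolan-2-one
Conditions: BH3·SMe2, THF, 0 °C to rt; MeOH quench
Reagents that add atoms: none
Why: Borane reduces the carboxylic acid chemoselectively beside the lactone and does not touch the stereocentre, which comes from the purchased acid.

Step 17
Reactants: 30 (S)-4-(hydroxymethyl)oxolan-2-one
Product: 31 (R)-4-(iodomethyl)oxolan-2-one
Conditions: I2, PPh3, imidazole, CH2Cl2, 0 °C to rt
Reagents that add atoms: iodine (II)
Why: Appel-type iodination of the primary alcohol gives the iodide needed for zinc insertion.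

Step 18
Reactants: 31 (R)-4-(iodomethyl)oxolan-2-one; 28 (1R,2S)-1-[4-(benzyloxy)-3-methoxyphenyl]-2-[2-(benzyloxy)-5-bromo-3-methoxyphenyl]-1,3-bis[(tert-butyldimethylsilyl)oxy]propane
Product: 33 (4R)-4-{4-(benzyloxy)-3-[(1R,2S)-1-[4-(benzyloxy)-3-methoxyphenyl]-1,3-bis[(tert-butyldimethylsilyl)oxy]propan-2-yl]-5-methoxybenzyl}oxolan-2-one, via alkylzinc iodide 32 (not isolated)
Conditions: Zn dust (activated with 1,2-dibromoethane and Me3SiCl), LiCl, THF, 40 °C; then 28, Pd(OAc)2 (2 mol%), SPhos (4 mol%), THF, 50 °C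
Reagents that add atoms: none
Why: LiCl-promoted zinc insertion into the primary C–I bond gives a lactone-tolerant alkylzinc iodide that should undergo Negishi sp3–sp2 cross-coupling with the unhindered aryl bromide; the stereocentre beta to zinc is not involved.

Step 19
Reactants: 33 (4R)-4-{4-(benzyloxy)-3-[(1R,2S)-1-[4-(benzyloxy)-3-methoxyphenyl]-1,3-bis[(tert-butyldimethylsilyl)oxy]propan-2-yl]-5-methoxybenzyl}oxolan-2-one; 18 {[(2S,3R)-2-[4-(benzyloxy)-3-methoxyphenyl]-5-(bromomethyl)-7-methoxy-2,3-dihydro-1-benzofuran-3-yl]methoxy}(tert-butyl)dimethylsilane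
Product: 35 (3R,4R)-4-{4-(benzyloxy)-3-[(1R,2S)-1-[4-(benzyloxy)-3-methoxyphenyl]-1,3-bis[(tert-butyldimethylsilyl)oxy]propan-2-yl]-5-methoxybenzyl}-3-{[(2S,3R)-2-[4-(benzyloxy)-3-methoxyphenyl]-3-{[(tert-butyldimethylsilyl)oxy]methyl}-7-methoxy-2,3-dihydro-1-benzofuran-5-yl]methyl}oxolan-2-one, via lithium enolate 34 (not isolated)
Conditions: LiN(SiMe3)2, THF, −78 °C; then 18, DMPU, −78 to −30 °C
Reagents that add atoms: none
Why: Alkylation of the lactone lithium enolate by the benzylic bromide should occur anti to the C4 benzyl substituent and so set C3 as R, the trans-3,4-dibenzylbutyrolactone arrangement that is also the thermodynamic one.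

Step 20
Reactants: 35 the tris-silyl ether from step 19
Product: 36 (3R,4R)-4-{4-(benzyloxy)-3-[(1R,2S)-1-[4-(benzyloxy)-3-methoxyphenyl]-1,3-dihydroxypropan-2-yl]-5-methoxybenzyl}-3-{[(2S,3R)-2-[4-(benzyloxy)-3-methoxyphenyl]-3-(hydroxymethyl)-7-methoxy-2,3-dihydro-1-benzofuran-5-yl]methyl}oxolan-2-one
Conditions: Bu4NF, AcOH, THF, 0 °C to rt
Reagents that add atoms: none
Why: Fluoride-mediated cleavage of the three silyl ethers, buffered with acetic acid so that the lactone is not opened.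

Step 21
Reactants: 36 the triol from step 20
Product: 37 (3R,4R)-4-{4-(benzyloxy)-3-[(2S)-1-[4-(benzyloxy)-3-methoxyphenyl]-3-hydroxy-1-oxopropan-2-yl]-5-methoxybenzyl}-3-{[(2S,3R)-2-[4-(benzyloxy)-3-methoxyphenyl]-3-(hydroxymethyl)-7-methoxy-2,3-dihydro-1-benzofuran-5-yl]methyl}oxolan-2-one
Conditions: activated MnO2 (excess), CH2Cl2, rt
Reagents that add atoms: none
Why: MnO2 oxidises benzylic but not saturated primary alcohols, so only the electron-rich benzylic carbinol should give the aryl ketone, and the neutral heterogeneous medium should leave the alpha-aryl stereocentre and the beta-hydroxy group untouched.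

Step 22
Reactants: 37 the tris-benzyl ether ketone from step 21
Product: 38 CNP0111438.1, (3R,4R)-4-{4-hydroxy-3-[(2S)-3-hydroxy-1-(4-hydroxy-3-methoxyphenyl)-1-oxopropan-2-yl]-5-methoxybenzyl}-3-{[(2S,3R)-3-(hydroxymethyl)-2-(4-hydroxy-3-methoxyphenyl)-7-methoxy-2,3-dihydro-1-benzofuran-5-yl]methyl}oxolan-2-one
Conditions: H2 (1 atm), 10% Pd/C, EtOAc–EtOH, rt
Reagents that add atoms: none
Why: Hydrogenolysis of the three aryl benzyl ethers over palladium on carbon is neutral and should spare the aryl ketone, the dihydrobenzofuran and the epimerisable alpha-aryl centre.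

**Compound list**

1 | 5-bromo-2-hydroxy-3-methoxybenzaldehyde | O=Cc1cc(Br)cc(OC)c1O | starting material
2 | 5-bromo-3-methoxy-2-(methoxymethoxy)benzaldehyde | COCOc1c(OC)cc(Br)cc1C=O | intermediate
3 | 1-[5-bromo-3-methoxy-2-(methoxymethoxy)phenyl]-2,2,2-trichloroethanol (racemic) | COCOc1c(OC)cc(Br)cc1C(O)C(Cl)(Cl)Cl | intermediate (not isolated)
4 | 2-[5-bromo-3-methoxy-2-(methoxymethoxy)phenyl]acetic acid | COCOc1c(OC)cc(Br)cc1CC(=O)O | intermediate
5 | (S)-4-benzyloxazolidin-2-one | O=C1N[C@@H](Cc2ccccc2)CO1 | starting material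
6 | 2-[5-bromo-3-methoxy-2-(methoxymethoxy)phenyl]acetic pivalic anhydride | COCOc1c(OC)cc(Br)cc1CC(=O)OC(=O)C(C)(C)C | intermediate (not isolated)
7 | (S)-4-benzyl-3-{2-[5-bromo-3-methoxy-2-(methoxymethoxy)phenyl]acetyl}oxazolidin-2-one | COCOc1c(OC)cc(Br)cc1CC(=O)N1[C@@H](Cc2ccccc2)COC1=O | intermediate
8 | 4-(benzyloxy)-3-methoxybenzaldehyde | COc1cc(C=O)ccc1OCc1ccccc1 | starting material
9 | Z di-n-butylboron enolate of 7 | CCCCB(CCCC)O/C(=C\c1cc(Br)cc(OC)c1OCOC)N1[C@@H](Cc2ccccc2)COC1=O | intermediate (not isolated)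
10 | (S)-4-benzyl-3-{(2S,3S)-3-[4-(benzyloxy)-3-methoxyphenyl]-2-[5-bromo-3-methoxy-2-(methoxymethoxy)phenyl]-3-hydroxypropanoyl}oxazolidin-2-one | COc1cc([C@@H](O)[C@@H](C(=O)N2[C@@H](Cc3ccccc3)COC2=O)c2cc(Br)cc(OC)c2OCOC)ccc1OCc1ccccc1 | intermediate
11 | (1S,2R)-1-[4-(benzyloxy)-3-methoxyphenyl]-2-[5-bromo-3-methoxy-2-(methoxymethoxy)phenyl]propane-1,3-diol | COc1cc([C@@H](O)[C@@H](CO)c2cc(Br)cc(OC)c2OCOC)ccc1OCc1ccccc1 | intermediate
12 | (1S,2R)-1-[4-(benzyloxy)-3-methoxyphenyl]-2-(5-bromo-2-hydroxy-3-methoxyphenyl)propane-1,3-diol | COc1cc([C@@H](O)[C@@H](CO)c2cc(Br)cc(OC)c2O)ccc1OCc1ccccc1 | intermediate (not isolated)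
13 | [(2S,3R)-2-[4-(benzyloxy)-3-methoxyphenyl]-5-bromo-7-methoxy-2,3-dihydro-1-benzofuran-3-yl]methanol | Brc1cc(OC)c2c(c1)[C@H](CO)[C@@H](c1ccc(OCc3ccccc3)c(OC)c1)O2 | intermediate
14 | tert-butyl{[(2S,3R)-2-[4-(benzyloxy)-3-methoxyphenyl]-5-bromo-7-methoxy-2,3-dihydro-1-benzofuran-3-yl]methoxy}dimethylsilane | Brc1cc(OC)c2c(c1)[C@H](CO[Si](C)(C)C(C)(C)C)[C@@H](c1ccc(OCc3ccccc3)c(OC)c1)O2 | intermediate
15 | 5-lithio derivative of 14 (lithium in place of bromine) | [Li]c1cc(OC)c2c(c1)[C@H](CO[Si](C)(C)C(C)(C)C)[C@@H](c1ccc(OCc3ccccc3)c(OC)c1)O2 | intermediate (not isolated)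
16 | (2S,3R)-2-[4-(benzyloxy)-3-methoxyphenyl]-3-{[(tert-butyldimethylsilyl)oxy]methyl}-7-methoxy-2,3-dihydro-1-benzofuran-5-carbaldehyde | O=Cc1cc(OC)c2c(c1)[C@H](CO[Si](C)(C)C(C)(C)C)[C@@H](c1ccc(OCc3ccccc3)c(OC)c1)O2 | intermediate (not isolated)
17 | [(2S,3R)-2-[4-(benzyloxy)-3-methoxyphenyl]-3-{[(tert-butyldimethylsilyl)oxy]methyl}-7-methoxy-2,3-dihydro-1-benzofuran-5-yl]methanol | OCc1cc(OC)c2c(c1)[C@H](CO[Si](C)(C)C(C)(C)C)[C@@H](c1ccc(OCc3ccccc3)c(OC)c1)O2 | intermediate
18 | {[(2S,3R)-2-[4-(benzyloxy)-3-methoxyphenyl]-5-(bromomethyl)-7-methoxy-2,3-dihydro-1-benzofuran-3-yl]methoxy}(tert-butyl)dimethylsilane | BrCc1cc(OC)c2c(c1)[C@H](CO[Si](C)(C)C(C)(C)C)[C@@H](c1ccc(OCc3ccccc3)c(OC)c1)O2 | intermediate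
19 | 2-(benzyloxy)-5-bromo-3-methoxybenzaldehyde | O=Cc1cc(Br)cc(OC)c1OCc1ccccc1 | intermediate
20 | 1-[2-(benzyloxy)-5-bromo-3-methoxyphenyl]-2,2,2-trichloroethanol (racemic) | OC(c1cc(Br)cc(OC)c1OCc1ccccc1)C(Cl)(Cl)Cl | intermediate (not isolated)
21 | 2-[2-(benzyloxy)-5-bromo-3-methoxyphenyl]acetic acid | OC(=O)Cc1cc(Br)cc(OC)c1OCc1ccccc1 | intermediate
22 | (R)-4-benzyloxazolidin-2-one | O=C1N[C@H](Cc2ccccc2)CO1 | starting material
23 | 2-[2-(benzyloxy)-5-bromo-3-methoxyphenyl]acetic pivalic anhydride | CC(C)(C)C(=O)OC(=O)Cc1cc(Br)cc(OC)c1OCc1ccccc1 | intermediate (not isolated)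
24 | (R)-4-benzyl-3-{2-[2-(benzyloxy)-5-bromo-3-methoxyphenyl]acetyl}oxazolidin-2-one | O=C(Cc1cc(Br)cc(OC)c1OCc1ccccc1)N1[C@H](Cc2ccccc2)COC1=O | intermediate
25 | Z di-n-butylboron enolate of 24 | CCCCB(CCCC)O/C(=C\c1cc(Br)cc(OC)c1OCc1ccccc1)N1[C@H](Cc2ccccc2)COC1=O | intermediate (not isolated)
26 | (R)-4-benzyl-3-{(2R,3R)-3-[4-(benzyloxy)-3-methoxyphenyl]-2-[2-(benzyloxy)-5-bromo-3-methoxyphenyl]-3-hydroxypropanoyl}oxazolidin-2-one | COc1cc([C@H](O)[C@H](C(=O)N2[C@H](Cc3ccccc3)COC2=O)c2cc(Br)cc(OC)c2OCc2ccccc2)ccc1OCc1ccccc1 | intermediate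
27 | (1R,2S)-1-[4-(benzyloxy)-3-methoxyphenyl]-2-[2-(benzyloxy)-5-bromo-3-methoxyphenyl]propane-1,3-diol | COc1cc([C@H](O)[C@H](CO)c2cc(Br)cc(OC)c2OCc2ccccc2)ccc1OCc1ccccc1 | intermediate
28 | (1R,2S)-1-[4-(benzyloxy)-3-methoxyphenyl]-2-[2-(benzyloxy)-5-bromo-3-methoxyphenyl]-1,3-bis[(tert-butyldimethylsilyl)oxy]propane | COc1cc([C@H](O[Si](C)(C)C(C)(C)C)[C@H](CO[Si](C)(C)C(C)(C)C)c2cc(Br)cc(OC)c2OCc2ccccc2)ccc1OCc1ccccc1 | intermediate
29 | (R)-paraconic acid [(3R)-5-oxooxolane-3-carboxylic acid] | O=C1C[C@@H](C(=O)O)CO1 | starting material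
30 | (S)-4-(hydroxymethyl)oxolan-2-one | O=C1C[C@@H](CO)CO1 | intermediate
31 | (R)-4-(iodomethyl)oxolan-2-one | O=C1C[C@@H](CI)CO1 | intermediate
32 | {[(3R)-5-oxooxolan-3-yl]methyl}zinc iodide | O=C1C[C@@H](C[Zn]I)CO1 | intermediate (not isolated)
33 | (4R)-4-{4-(benzyloxy)-3-[(1R,2S)-1-[4-(benzyloxy)-3-methoxyphenyl]-1,3-bis[(tert-butyldimethylsilyl)oxy]propan-2-yl]-5-methoxybenzyl}oxolan-2-one | COc1cc([C@H](O[Si](C)(C)C(C)(C)C)[C@H](CO[Si](C)(C)C(C)(C)C)c2cc(C[C@H]3COC(=O)C3)cc(OC)c2OCc2ccccc2)ccc1OCc1ccccc1 | intermediate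
34 | lithium enolate of 33 (lactone C2–O–Li and C2=C3) | COc1cc([C@H](O[Si](C)(C)C(C)(C)C)[C@H](CO[Si](C)(C)C(C)(C)C)c2cc(C[C@H]3COC(O[Li])=C3)cc(OC)c2OCc2ccccc2)ccc1OCc1ccccc1 | intermediate (not isolated)
35 | (3R,4R)-4-{4-(benzyloxy)-3-[(1R,2S)-1-[4-(benzyloxy)-3-methoxyphenyl]-1,3-bis[(tert-butyldimethylsilyl)oxy]propan-2-yl]-5-methoxybenzyl}-3-{[(2S,3R)-2-[4-(benzyloxy)-3-methoxyphenyl]-3-{[(tert-butyldimethylsilyl)oxy]methyl}-7-methoxy-2,3-dihydro-1-benzofuran-5-yl]methyl}oxolan-2-one | COc1cc([C@H](O[Si](C)(C)C(C)(C)C)[C@H](CO[Si](C)(C)C(C)(C)C)c2cc(C[C@H]3COC(=O)[C@@H]3Cc3cc(OC)c4c(c3)[C@H](CO[Si](C)(C)C(C)(C)C)[C@@H](c3ccc(OCc5ccccc5)c(OC)c3)O4)cc(OC)c2OCc2ccccc2)ccc1OCc1ccccc1 | intermediate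
36 | (3R,4R)-4-{4-(benzyloxy)-3-[(1R,2S)-1-[4-(benzyloxy)-3-methoxyphenyl]-1,3-dihydroxypropan-2-yl]-5-methoxybenzyl}-3-{[(2S,3R)-2-[4-(benzyloxy)-3-methoxyphenyl]-3-(hydroxymethyl)-7-methoxy-2,3-dihydro-1-benzofuran-5-yl]methyl}oxolan-2-one | COc1cc([C@H](O)[C@H](CO)c2cc(C[C@H]3COC(=O)[C@@H]3Cc3cc(OC)c4c(c3)[C@H](CO)[C@@H](c3ccc(OCc5ccccc5)c(OC)c3)O4)cc(OC)c2OCc2ccccc2)ccc1OCc1ccccc1 | intermediate
37 | (3R,4R)-4-{4-(benzyloxy)-3-[(2S)-1-[4-(benzyloxy)-3-methoxyphenyl]-3-hydroxy-1-oxopropan-2-yl]-5-methoxybenzyl}-3-{[(2S,3R)-2-[4-(benzyloxy)-3-methoxyphenyl]-3-(hydroxymethyl)-7-methoxy-2,3-dihydro-1-benzofuran-5-yl]methyl}oxolan-2-one | COc1cc(C(=O)[C@H](CO)c2cc(C[C@H]3COC(=O)[C@@H]3Cc3cc(OC)c4c(c3)[C@H](CO)[C@@H](c3ccc(OCc5ccccc5)c(OC)c3)O4)cc(OC)c2OCc2ccccc2)ccc1OCc1ccccc1 | intermediate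
38 | CNP0111438.1, (3R,4R)-4-{4-hydroxy-3-[(2S)-3-hydroxy-1-(4-hydroxy-3-methoxyphenyl)-1-oxopropan-2-yl]-5-methoxybenzyl}-3-{[(2S,3R)-3-(hydroxymethyl)-2-(4-hydroxy-3-methoxyphenyl)-7-methoxy-2,3-dihydro-1-benzofuran-5-yl]methyl}oxolan-2-one | COc1cc(C(=O)[C@H](CO)c2cc(C[C@H]3COC(=O)[C@@H]3Cc3cc(OC)c4c(c3)[C@H](CO)[C@@H](c3ccc(O)c(OC)c3)O4)cc(OC)c2O)ccc1O | target

**Step count and risks**

Total step count: 22. Longest linear sequence: 13 steps (steps 1 to 9, then 19 to 22).

The three steps most likely to fail: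

First, step 6 (key step). The benzylic cation may fragment with loss of formaldehyde from the neighbouring hydroxymethyl group (stilbene formation) or eliminate before the phenol closes, and acetal cleavage may lag behind ionisation. The fallback sets out from aldol adduct 10 and closes the ring before the auxiliary is removed, where the carbon next to the cation carries an acyl group and cannot leave as formaldehyde. HCl in MeOH–THF should first give in the flask the free phenol (S)-4-benzyl-3-{(2S,3S)-3-[4-(benzyloxy)-3-methoxyphenyl]-2-(5-bromo-2-hydroxy-3-methoxyphenyl)-3-hydroxypropanoyl}oxazolidin-2-one F1 and from it the cyclised imide (S)-4-benzyl-3-{[(2S,3S)-2-[4-(benzyloxy)-3-methoxyphenyl]-5-bromo-7-methoxy-2,3-dihydro-1-benzofuran-3-yl]carbonyl}oxazolidin-2-one F2. LiBH4 reduction of F2 then comes back to the route at 13.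

Second, step 21. The hindered secondary carbinol may oxidise slowly, and forcing may bring oxidation of the primary alcohols or dehydrogenation at C2 of the dihydrobenzofuran. The fallback sets out from triol 36 and turns chemoselectivity into a protecting-group problem. Selective silylation of the two primary alcohols (TBSCl, imidazole, DMF, 0 °C) should give (3R,4R)-4-{4-(benzyloxy)-3-[(1R,2S)-1-[4-(benzyloxy)-3-methoxyphenyl]-3-[(tert-butyldimethylsilyl)oxy]-1-hydroxypropan-2-yl]-5-methoxybenzyl}-3-{[(2S,3R)-2-[4-(benzyloxy)-3-methoxyphenyl]-3-{[(tert-butyldimethylsilyl)oxy]methyl}-7-methoxy-2,3-dihydro-1-benzofuran-5-yl]methyl}oxolan-2-one F3. Dess–Martin periodinane buffered with NaHCO3 should then give the ketone (3R,4R)-4-{4-(benzyloxy)-3-[(2S)-1-[4-(benzyloxy)-3-methoxyphenyl]-3-[(tert-butyldimethylsilyl)oxy]-1-oxopropan-2-yl]-5-methoxybenzyl}-3-{[(2S,3R)-2-[4-(benzyloxy)-3-methoxyphenyl]-3-{[(tert-butyldimethylsilyl)oxy]methyl}-7-methoxy-2,3-dihydro-1-benzofuran-5-yl]methyl}oxolan-2-one F4. Desilylation with HF·pyridine in THF comes back to the route at 37.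

Third, step 22. Over-reduction on palladium (aryl ketone to carbinol, hydrogenolysis of the benzylic C2–O1 bond) or epimerisation of the alpha-aryl ketone may occur during a long reaction. The fallback sets out from 37 and cleaves the three aryl benzyl ethers without hydrogen, by BCl3 with pentamethylbenzene as cation scavenger in CH2Cl2 at −78 °C and a cold methanol quench. It goes directly to 38 and makes no new compound.

Further compounds
F1 | step 6 | (S)-4-benzyl-3-{(2S,3S)-3-[4-(benzyloxy)-3-methoxyphenyl]-2-(5-bromo-2-hydroxy-3-methoxyphenyl)-3-hydroxypropanoyl}oxazolidin-2-one | COc1cc([C@@H](O)[C@@H](C(=O)N2[C@@H](Cc3ccccc3)COC2=O)c2cc(Br)cc(OC)c2O)ccc1OCc1ccccc1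
F2 | step 6 | (S)-4-benzyl-3-{[(2S,3S)-2-[4-(benzyloxy)-3-methoxyphenyl]-5-bromo-7-methoxy-2,3-dihydro-1-benzofuran-3-yl]carbonyl}oxazolidin-2-one | Brc1cc(OC)c2c(c1)[C@H](C(=O)N1[C@@H](Cc3ccccc3)COC1=O)[C@@H](c1ccc(OCc3ccccc3)c(OC)c1)O2
F3 | step 21 | (3R,4R)-4-{4-(benzyloxy)-3-[(1R,2S)-1-[4-(benzyloxy)-3-methoxyphenyl]-3-[(tert-butyldimethylsilyl)oxy]-1-hydroxypropan-2-yl]-5-methoxybenzyl}-3-{[(2S,3R)-2-[4-(benzyloxy)-3-methoxyphenyl]-3-{[(tert-butyldimethylsilyl)oxy]methyl}-7-methoxy-2,3-dihydro-1-benzofuran-5-yl]methyl}oxolan-2-one | COc1cc([C@H](O)[C@H](CO[Si](C)(C)C(C)(C)C)c2cc(C[C@H]3COC(=O)[C@@H]3Cc3cc(OC)c4c(c3)[C@H](CO[Si](C)(C)C(C)(C)C)[C@@H](c3ccc(OCc5ccccc5)c(OC)c3)O4)cc(OC)c2OCc2ccccc2)ccc1OCc1ccccc1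
F4 | step 21 | (3R,4R)-4-{4-(benzyloxy)-3-[(2S)-1-[4-(benzyloxy)-3-methoxyphenyl]-3-[(tert-butyldimethylsilyl)oxy]-1-oxopropan-2-yl]-5-methoxybenzyl}-3-{[(2S,3R)-2-[4-(benzyloxy)-3-methoxyphenyl]-3-{[(tert-butyldimethylsilyl)oxy]methyl}-7-methoxy-2,3-dihydro-1-benzofuran-5-yl]methyl}oxolan-2-one | COc1cc(C(=O)[C@H](CO[Si](C)(C)C(C)(C)C)c2cc(C[C@H]3COC(=O)[C@@H]3Cc3cc(OC)c4c(c3)[C@H](CO[Si](C)(C)C(C)(C)C)[C@@H](c3ccc(OCc5ccccc5)c(OC)c3)O4)cc(OC)c2OCc2ccccc2)ccc1OCc1ccccc1
F0 | step 22 | none | none
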